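**Strategy.** The flavanone is disconnected at C2–C3 and C4–C4a of ring C. O1–C2 plus the ortho carbon C4a of the symmetric 3,4,5-trimethoxyphenoxy ring A act as a cationic 2-oxadiene (C2=O1+–C8a=C4a), and ethyl vinyl ether supplies C3–C4 with the C4 oxygen. One catalyst-controlled cationic [4+2] annulation thus closes ring C, forms both C–C bonds and sets C2 as S; C4 emerges as an ethyl ether, a masked ketone. The precursor is the O-aryl O-methyl acetal of veratraldehyde with 3,4,5-trimethoxyphenol, converted in the flask into its α-chloro ether so that only the O-aryl oxocarbenium ion forms. Oxidation at C4 then gives the target.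

Key step: step 3

Remark: the annulation product is written as the 2,4-cis isomer (2S,4S), but C4 becomes trigonal in step 4, so any trans (2S,4R) material converges on the same flavanone; catalyst T in step 3 is 1-[3,5-bis(trifluoromethyl)phenyl]-3-{3,3-dimethyl-1-oxo-1-[2-(phenanthren-9-yl)pyrrolidin-1-yl]butan-2-yl}thiourea (tert-leucine-derived, single stereoisomer), and which antipode delivers 2S has to be fixed in the first runs.

Step 1
Reactants: 1 3,4-dimethoxybenzaldehyde (veratraldehyde)
Product: 2 4-(dimethoxymethyl)-1,2-dimethoxybenzene
Conditions: HC(OMe)3 (1.5 equiv), MeOH, p-TsOH·H2O (1 mol %), rt; then Et3N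
Reagents that add atoms: methanol CO; trimethyl orthoformate COC(OC)OC
Why: Acid-catalysed acetalisation by the orthoformate method, in which the orthoformate consumes the water released and drives the equilibrium to the dimethyl acetal.

Step 2
Reactants: 2 4-(dimethoxymethyl)-1,2-dimethoxybenzene; 3 3,4,5-trimethoxyphenol
Product: 5 5-[(3,4-dimethoxyphenyl)(methoxy)methoxy]-1,2,3-trimethoxybenzene, via 4-[chloro(methoxy)methyl]-1,2-dimethoxybenzene 4 (not isolated)
Conditions: AcCl (1.0 equiv), Zn(OAc)2 (0.1 mol %), toluene, 0 °C → rt; then 3, NaH (1.1 equiv), THF, 0 °C → rt; chromatography on Et3N-deactivated SiO2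
Reagents that add atoms: none
Why: Exchange of one acetal methoxy group for chloride by an acyl chloride (α-chloro ether synthesis) followed by Williamson-type O-alkylation of the sodium phenoxide, as in MOM protection of phenols, should give the mixed acetal with no acid present that could trigger Friedel–Crafts attack on the electron-rich ring of 3.

Step 3
Reactants: 5 5-[(3,4-dimethoxyphenyl)(methoxy)methoxy]-1,2,3-trimethoxybenzene; 6 ethyl vinyl ether
Product: 10 (2S,4S)-4-ethoxy-2-(3,4-dimethoxyphenyl)-5,6,7-trimethoxychromane, via aryloxy α-chloro ether 7 (not isolated), via O-aryl oxocarbenium chloride 8 (not isolated), via O-ethyl oxocarbenium chloride 9 (not isolated)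
Conditions: BCl3 (0.4 equiv), CH2Cl2, −78 → 0 °C, then evaporation; catalyst T (10 mol %), 6 (3 equiv), 2,6-di-tert-butyl-4-methylpyridine (1.2 equiv), t-BuOMe, −78 → −40 °C
Reagents that add atoms: none
Why: Proposed new method: BCl3 removes the methoxy group of 5 (the more basic, less hindered acetal oxygen) and returns chloride to give 7; the thiourea binds that chloride and ionises 7 to the ion pair 8, the CH2 terminus of 6 adds to C2, and the resulting cation 9 is trapped at once by C4a while the hindered pyridine takes up the proton. The closest known reactions are the achiral Lewis acid-promoted oxa-Povarov annulation of aryl methyl acetals with alkenes, thiourea-catalysed chloride-binding additions of nucleophiles to oxocarbenium ions made from α-chloro ethers, and the chiral-acid Povarov reaction of N-aryl imines with vinyl ethers; an enantioselective variant with an acyclic O-aryl oxocarbenium ion has not been shown. Ring C closes by intramolecular Friedel–Crafts attack of C4a on C4, 6-exo-trig with respect to the C4=O+ bond, so the overall event is a stepwise [4+2] of the 2-oxadiene C2=O1+–C8a=C4a with the vinyl ether. C2 is set by the catalyst in the first C–C bond formation, since the bound chloride stays in contact with the cation and the phenanthryl arm covers one face, leaving the other open to 6; C4 is set by the substrate through a chair-like closure with aryl and ethoxy equatorial (cis) and is erased in step 4. The step needs enantioface selectivity at C2, one-directional ionisation and a single ring-A regiochemistry: the second is secured by chloride being the only group the neutral catalyst can abstract (a protic chiral acid is avoided because aryl methyl acetals tend to expel the phenol under proton catalysis), the third by the mirror symmetry of the 3,4,5-trimethoxyphenoxy group, which makes its two ortho carbons one and the same site. That site lies between O1 and a methoxy group and para to another, which should let cyclisation outrun oligomerisation of the vinyl ether.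

Step 4
Reactants: 10 (2S,4S)-4-ethoxy-2-(3,4-dimethoxyphenyl)-5,6,7-trimethoxychromane
Product: 11 (2S)-5,6,7,3',4'-pentamethoxyflavanone
Conditions: DDQ (1.2 equiv), CH2Cl2–pH 7 phosphate buffer (10:1), 0 °C → rt
Reagents that add atoms: water O
Why: Oxidative cleavage of an electron-rich benzylic ether (the reaction that removes PMB and DMB groups): DDQ should abstract hydride from C4, which is benzylic to the tetraoxygenated ring A and α to the ethoxy oxygen, water adds to the carboxonium ion and ethanol is lost to leave the aryl ketone, while C2 is untouched and the neutral buffer avoids base-induced ring opening that would racemise the flavanone.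

**Compound list**
1 | 3,4-dimethoxybenzaldehyde (veratraldehyde) | COc1ccc(C=O)cc1OC | starting material
2 | 4-(dimethoxymethyl)-1,2-dimethoxybenzene | COc1ccc(C(OC)OC)cc1OC | intermediate
3 | 3,4,5-trimethoxyphenol | COc1cc(O)cc(OC)c1OC | starting material
4 | 4-[chloro(methoxy)methyl]-1,2-dimethoxybenzene (racemic) | COc1ccc(C(Cl)OC)cc1OC | intermediate (not isolated)
5 | 5-[(3,4-dimethoxyphenyl)(methoxy)methoxy]-1,2,3-trimethoxybenzene (racemic mixed acetal) | COc1ccc(C(OC)Oc2cc(OC)c(OC)c(OC)c2)cc1OC | intermediate
6 | ethyl vinyl ether | C=COCC | starting material
7 | 5-[chloro(3,4-dimethoxyphenyl)methoxy]-1,2,3-trimethoxybenzene (racemic) | COc1ccc(C(Cl)Oc2cc(OC)c(OC)c(OC)c2)cc1OC | intermediate (not isolated)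
8 | [(3,4-dimethoxyphenyl)methylidene](3,4,5-trimethoxyphenyl)oxonium chloride (ion pair, chloride bound to catalyst T) | COc1ccc(C=[O+]c2cc(OC)c(OC)c(OC)c2)cc1OC.[Cl-] | intermediate (not isolated)
9 | [(3S)-3-(3,4-dimethoxyphenyl)-3-(3,4,5-trimethoxyphenoxy)propylidene](ethyl)oxonium chloride (ion pair) | COc1ccc([C@H](CC=[O+]CC)Oc2cc(OC)c(OC)c(OC)c2)cc1OC.[Cl-] | intermediate (not isolated)
10 | (2S,4S)-4-ethoxy-2-(3,4-dimethoxyphenyl)-5,6,7-trimethoxychromane | COc1ccc([C@@H]2C[C@H](OCC)c3c(cc(OC)c(OC)c3OC)O2)cc1OC | intermediate
11 | (2S)-2-(3,4-dimethoxyphenyl)-5,6,7-trimethoxychroman-4-one, (2S)-5,6,7,3',4'-pentamethoxyflavanone | COc1ccc([C@@H]2CC(=O)c3c(cc(OC)c(OC)c3OC)O2)cc1OC | target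

**Step count.** Total: 4 steps. Longest linear sequence: 4 steps (1 → 2 → 5 → 10 → 11).

**Steps most likely to fail**

Step 3. The main danger is insufficient face discrimination when the vinyl ether attacks the ion pair. Cleavage of the acetal at the aryloxy oxygen during chloride exchange, cationic oligomerisation of the vinyl ether and intermolecular Friedel–Crafts alkylation of ring A could also lower the return. Fallback by known chemistry, setting out from 5: SnCl4 (1.1 equiv) and 6 in CH2Cl2 at −78 °C, the achiral Lewis acid oxa-Povarov annulation, should give racemic 4-ethoxy-2-(3,4-dimethoxyphenyl)-5,6,7-trimethoxychromane F1. DDQ in wet CH2Cl2, as in step 4, should turn it into racemic 2-(3,4-dimethoxyphenyl)-5,6,7-trimethoxychroman-4-one F2. Preparative HPLC of F2 on an amylose tris(3,5-dimethylphenylcarbamate) phase, a standard separation for flavanone enantiomers, then provides the 2S enantiomer and rejoins the route at 11.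

Step 4. Hydride abstraction could occur at C2 (a dimethoxybenzyl-type position) in competition with C4, the flavanone could be dehydrogenated further to the flavone, or the C4 cation could be captured by C8 of a second molecule. Fallback, setting out from 10: pyridinium p-toluenesulfonate in aqueous acetone at rt and high dilution exchanges ethoxy for hydroxy through the C4 cation stabilised by ring A and should give (2S)-2-(3,4-dimethoxyphenyl)-5,6,7-trimethoxychroman-4-ol F3 as a mixture of C4 epimers. Activated MnO2 in CH2Cl2 then oxidises this benzylic alcohol and returns to the route at 11.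

Step 2. The ambident phenoxide could be alkylated at the ring carbon ortho to oxygen, or the moisture-sensitive chloro ether 4 could hydrolyse before coupling. Fallback, setting out from 3: Williamson etherification with 3,4-dimethoxybenzyl chloride (K2CO3, DMF, rt) should give 5-[(3,4-dimethoxybenzyl)oxy]-1,2,3-trimethoxybenzene F4. Oxidative acetalisation of this dimethoxybenzyl ether with DDQ (1.1 equiv), MeOH (3 equiv), solid NaHCO3 and 4 Å sieves in CH2Cl2 at 0 °C (hydride abstraction at the benzylic CH2 and capture of the cation by methanol) then returns to the route at 5.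

**Further compounds**
F1 | step 3 | racemic 4-ethoxy-2-(3,4-dimethoxyphenyl)-5,6,7-trimethoxychromane (racemate, no stereodescriptors) | COc1ccc(C2CC(OCC)c3c(cc(OC)c(OC)c3OC)O2)cc1OC
F2 | step 3 | racemic 2-(3,4-dimethoxyphenyl)-5,6,7-trimethoxychroman-4-one (racemate, no stereodescriptors) | COc1ccc(C2CC(=O)c3c(cc(OC)c(OC)c3OC)O2)cc1OC
F3 | step 4 | (2S)-2-(3,4-dimethoxyphenyl)-5,6,7-trimethoxychroman-4-ol (C4 epimer mixture) | COc1ccc([C@@H]2CC(O)c3c(cc(OC)c(OC)c3OC)O2)cc1OC
F4 | step 2 | 5-[(3,4-dimethoxybenzyl)oxy]-1,2,3-trimethoxybenzene | COc1ccc(COc2cc(OC)c(OC)c(OC)c2)cc1OC
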